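All runs are calculated from invented constants, and the scatter is random.

**The question.** The amber, green and violet runs are the earlier evidence for a flask charged at 0.050 M of starting material.

| setting | amber | green | violet | flask |
|---|---|---|---|---|
| starting material | 0.034 M | 0.075 M | 0.050 M | 0.050 M |
| partner | 1.5 equiv | 1.5 equiv | 1.5 equiv | 1.50 equiv |
| capture agent | 1 mM | 1 mM | 2 mM | 1.00 mM |
| remark | run made earlier | run made earlier | run made earlier |  |
| time |  |  |  | 25 h |

- amber (time / h: starting material / %, mono adduct / %, bis adduct / %): 2.50: 90.5, 8.6, 0.6; 5.00: 86.1, 7.7, 3.8; 8.00: 84.8, 8.3, 2.9; 15.0: 85.3, 7.7, 4.5; 30.0: 86.9, 7.7, 4.4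
- green (time / h: starting material / %, mono adduct / %, bis adduct / %): 2.50: 82.4, 11.1, 6.3; 8.00: 76.2, 12.3, 8.2; 15.0: 76.3, 12.0, 7.4; 20.0: 75.9, 12.4, 9.6; 30.0: 76.2, 12.6, 9.0
- violet (time / h: starting material / %, mono adduct / %, bis adduct / %): 6.00: 83.0, 9.2, 6.0; 12.0: 81.3, 8.3, 4.6; 20.0: 81.3, 8.7, 4.3; 25.0: 83.0, 8.3, 6.0; 30.0: 82.2, 9.0, 4.2

(standard deviation of a reading: 1 percentage point)



- how much starting material there is at 25 h, in percent of the starting material charged
- how much mono adduct there is at 25 h, in percent of the starting material charged
- how much bis adduct there is at 25 h, in percent of the starting material charged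
- how much tris adduct there is at 25 h, in percent of the starting material charged

**First instants.** Read the amber run: at 2.50 h it holds 90.5% starting material, 8.6% mono adduct and 0.6% bis adduct, so mono adduct leads.

**The middle.** At 8.00 h amber reads 84.8% starting material, and at 8.00 h green reads 76.2%. Hold what follows against the scatter of 1 percentage point: at 30.0 h amber reads 86.9% and green 76.2%. Against that scatter these starting material readings show no clear trend with time, while amber and green, which differ in their charge, stay apart.

**The end.** Average the flat readings from those times onward and take the converted share, the starting material gone: 14.3% in amber, 23.9% in green. Work in logarithms. From amber to green the charge rises by 0.344 powers of ten and the converted share by 0.223. That makes 0.644 powers of ten of converted share per power of ten of charge, with partner equivalents and capture agent held as in these two runs, a reading named the conversion exponent.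

**My reckoning.** This flask lies 0.167 powers of ten above amber in charge, with the partner equivalents and capture agent of amber. The exponent therefore adds 0.108 powers of ten, which gives a converted share of 18.4% and 81.6% starting material at 25 h. The exponent says nothing about the split among adducts.

**The forecast.** It holds that “the flask should sit on an equilibrium plateau” and gives 81.5% starting material, 9.7% mono adduct, 6% bis adduct and 1% tris adduct.

**The result.** The flask gives 81.6% starting material, 9.75% mono adduct, 5.82% bis adduct and 0.798% tris adduct, a converted share of 18.4% against 18.4% from the exponent 0.644. By 5.00 h the flask had behind it 96% of the turnover up to 25 h of the step from starting material and partner to mono adduct, and 95% of that of the partner's decay to decomposed reagent; partner fell from 22.8% of its charge at 2.50 h to 0.0549% at 12.5 h. Meanwhile capture agent kept forming trapped intermediate, which rose from 0.718% at 2.50 h to 2.00% at 25.0 h, when 0.181% of the capture agent remained.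

    starting material + partner → mono adduct + by-product (k = 1.60 /M/h)
    partner + mono adduct → bis adduct + by-product (k = 7.90 /M/h)
    partner + bis adduct → tris adduct + by-product (k = 2.80 /M/h)
    partner + tris adduct → tetra adduct + by-product (k = 0.0450 /M/h)
    mono adduct + capture agent → trapped intermediate (k = 53.0 /M/h)
    partner → decomposed reagent (k = 0.490 /h)

**Second flask.** For a neighbour charged at 0.085 M, the exponent 0.644 gives a converted share of 25.9%, leaving 74.1% starting material. The computed neighbour holds 73.9% starting material at 25.0 h.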